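**Plan**
- Ring A is numbered O1, C2 (3,4-dimethoxyphenyl), C3 (CH2OH), C4 (OAc and arylmethyl), C5 (CH2). The tertiary acetate at C4 is the Baeyer–Villiger image of an acetyl group and hence of a vinyl group, so the quaternary C4 next to C5H2–O1 is the substituted terminus of a π-allylpalladium unit that carries its own alkoxide.
- Retrosynthetic cuts, in order: the two O–benzyl groups, C4–O (back to C4–vinyl), the second carboxyl carbon at C3, then O1–C2 and C3–C4 of ring A together. This leaves a 4-arylmethyl-4-vinyl-1,3-dioxolan-2-one and an arylidene malonate.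
- Forward: eugenol is taken to the racemic carbonate (7 steps) and veratraldehyde to the acceptor (1 step). One palladium-catalysed decarboxylative (3+2) annulation builds ring A, the only ring formed, and 6 further steps adjust C3 and turn vinyl into acetate.
- Stereochemistry: C4 comes from the chiral phosphoramidite–palladium catalyst acting on a π-allyl whose precursor stereocentre is erased. C2 comes from the ring closure (aryl cis to vinyl), C3 from equilibration of the ester trans to the C2 aryl group, and the C4–O configuration from retentive migration in the Baeyer–Villiger step.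

Key step: step 9

Remark: all locants follow the ring A numbering above, also where a systematic name would count the other way; both antipodes of the phosphoramidite are available, and the one that delivers (4S) is to be fixed in a first small run.

Step 1
Reactants: 1 eugenol (4-allyl-2-methoxyphenol)
Product: 2 4-allyl-1-(benzyloxy)-2-methoxybenzene
Conditions: BnBr, K2CO3, DMF, 25 °C
Reagents that add atoms: benzyl bromide, BrCc1ccccc1
Why: Williamson etherification of the phenoxide; the benzyl ether should survive every later base and oxidant and is removed in the last step.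

Step 2
Reactants: 2 4-allyl-1-(benzyloxy)-2-methoxybenzene
Product: 3 (±)-3-[4-(benzyloxy)-3-methoxyphenyl]propane-1,2-diol
Conditions: OsO4 (2 mol %), NMO, acetone/H2O, 25 °C
Reagents that add atoms: N-methylmorpholine N-oxide, C[N+]1([O-])CCOCC1; water, O
Why: catalytic OsO4/NMO syn-dihydroxylation of the monosubstituted alkene; the new carbinol centre may be racemic because it is oxidised in step 4.

Step 3
Reactants: 3 (±)-3-[4-(benzyloxy)-3-methoxyphenyl]propane-1,2-diol
Product: 4 (±)-1-[4-(benzyloxy)-3-methoxyphenyl]-3-[(tert-butyldimethylsilyl)oxy]propan-2-ol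
Conditions: TBSCl, imidazole, CH2Cl2, 0 °C
Reagents that add atoms: tert-butyldimethylsilyl chloride, CC(C)(C)[Si](C)(C)Cl
Why: silyl ether formation, selective for the primary hydroxyl of the 1,2-diol on steric grounds.

Step 4
Reactants: 4 (±)-1-[4-(benzyloxy)-3-methoxyphenyl]-3-[(tert-butyldimethylsilyl)oxy]propan-2-ol
Product: 5 1-[4-(benzyloxy)-3-methoxyphenyl]-3-[(tert-butyldimethylsilyl)oxy]propan-2-one
Conditions: Dess–Martin periodinane, CH2Cl2, 25 °C
Reagents that add atoms: none
Why: Dess–Martin oxidation of the secondary alcohol under near-neutral conditions that spare the silyl ether and the enolisable benzylic position.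

Step 5
Reactants: 5 1-[4-(benzyloxy)-3-methoxyphenyl]-3-[(tert-butyldimethylsilyl)oxy]propan-2-one; 6 vinylmagnesium bromide
Product: 7 (±)-1-[4-(benzyloxy)-3-methoxyphenyl]-2-{[(tert-butyldimethylsilyl)oxy]methyl}but-3-en-2-ol
Conditions: THF, −78 → 0 °C
Reagents that add atoms: none
Why: Grignard 1,2-addition to a ketone activated by its α-silyloxy group, run cold to limit enolisation at the benzylic CH2; the racemic tertiary carbinol is acceptable because this centre is ionised in step 9.

Step 6
Reactants: 7 (±)-1-[4-(benzyloxy)-3-methoxyphenyl]-2-{[(tert-butyldimethylsilyl)oxy]methyl}but-3-en-2-ol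
Product: 8 (±)-2-{[4-(benzyloxy)-3-methoxyphenyl]methyl}but-3-ene-1,2-diol
Conditions: TBAF, THF, 0 °C
Reagents that add atoms: none
Why: fluoride-mediated desilylation frees the primary alcohol without touching the tertiary allylic alcohol.

Step 7
Reactants: 8 (±)-2-{[4-(benzyloxy)-3-methoxyphenyl]methyl}but-3-ene-1,2-diol
Product: 9 (±)-4-{[4-(benzyloxy)-3-methoxyphenyl]methyl}-4-ethenyl-1,3-dioxolan-2-one
Conditions: CDI, DMAP (cat.), CH2Cl2, 25 °C
Reagents that add atoms: 1,1'-carbonyldiimidazole, O=C(n1ccnc1)n1ccnc1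
Why: cyclic carbonate formation from a 1,2-diol: the primary hydroxyl is acylated and the tertiary hydroxyl closes onto the imidazole carboxylate in a 5-exo-trig acyl substitution.

Step 8
Reactants: 10 3,4-dimethoxybenzaldehyde; 11 dimethyl malonate
Product: 12 dimethyl 2-[(3,4-dimethoxyphenyl)methylidene]propanedioate
Conditions: piperidine (cat.), AcOH (cat.), toluene, reflux, Dean–Stark
Reagents that add atoms: none
Why: Knoevenagel condensation driven by azeotropic removal of water; the two ester groups are identical, so only one alkene isomer exists.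

Step 9
Reactants: 9 (±)-4-{[4-(benzyloxy)-3-methoxyphenyl]methyl}-4-ethenyl-1,3-dioxolan-2-one; 12 dimethyl 2-[(3,4-dimethoxyphenyl)methylidene]propanedioate
Product: 13 dimethyl (2R,4S)-4-{[4-(benzyloxy)-3-methoxyphenyl]methyl}-2-(3,4-dimethoxyphenyl)-4-ethenyloxolane-3,3-dicarboxylate (C2 aryl cis to C4 vinyl)
Conditions: Pd2(dba)3·CHCl3 (2.5 mol %), BINOL-derived N,N-bis(1-phenylethyl)phosphoramidite (10 mol %), THF, 40 °C
Reagents that add atoms: none
Why: Zerovalent palladium ionises the tertiary allylic C–O bond of 9 and CO2 is lost, which gives a π-allylpalladium cation tethered to a primary alkoxide; the carbonate stereocentre is erased and the two allyl faces interconvert by π–σ–π isomerisation. The alkoxide adds reversibly to the β-carbon of 12 (O1–C2), and the malonate anion so formed attacks the substituted allyl terminus anti to palladium (C3–C4), closing ring A in a 5-exo mode. The closest known reaction type is the palladium-catalysed asymmetric decarboxylative (3+2) cycloaddition of 4-substituted vinylethylene carbonates with doubly activated alkenes, which gives 4-vinyl tetrahydrofurans with a quaternary C4. C4 is set by the chiral phosphoramidite, which selects the allyl face in the C–C bond-forming step; C2 is set in the ring-closing transition state, where the C2 aryl group and the bulky palladium-bound allyl residue should both lie pseudo-equatorial, so that aryl and vinyl end up cis. The step needs branched regioselectivity and 2,4-cis diastereoselectivity: the tether secures the first (five- against seven-membered ring) and the reversible oxa-Michael addition the second, because the adducts can equilibrate before the slower alkylation; the relative configuration is to be checked by NOE before going on.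

Step 10
Reactants: 13 dimethyl (2R,4S)-4-{[4-(benzyloxy)-3-methoxyphenyl]methyl}-2-(3,4-dimethoxyphenyl)-4-ethenyloxolane-3,3-dicarboxylate
Product: 15 methyl (2S,3S,4S)-4-{[4-(benzyloxy)-3-methoxyphenyl]methyl}-2-(3,4-dimethoxyphenyl)-4-ethenyloxolane-3-carboxylate (2,3-trans ester), via C3-epimeric cis ester 14 (not isolated)
Conditions: LiCl, H2O, DMSO, 150 °C; then NaOMe (cat.), MeOH, 25 °C
Reagents that add atoms: none
Why: Krapcho dealkoxycarbonylation (chloride attack at an ester methyl group, loss of CO2, protonation of the ester enolate) followed by base equilibration through the ester enolate, which should place the C3 ester trans to the C2 aryl group; the quaternary C4 and the ether carbon C2 cannot epimerise by enolisation.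

Step 11
Reactants: 15 methyl (2S,3S,4S)-4-{[4-(benzyloxy)-3-methoxyphenyl]methyl}-2-(3,4-dimethoxyphenyl)-4-ethenyloxolane-3-carboxylate
Product: 16 [(2S,3R,4S)-4-{[4-(benzyloxy)-3-methoxyphenyl]methyl}-2-(3,4-dimethoxyphenyl)-4-ethenyloxolan-3-yl]methanol
Conditions: LiAlH4, THF, 0 °C
Reagents that add atoms: none
Why: LiAlH4 reduction of the ester to the primary alcohol; the isolated vinyl group and the ethers are inert, and C3 is no longer epimerisable afterwards.

Step 12
Reactants: 16 [(2S,3R,4S)-4-{[4-(benzyloxy)-3-methoxyphenyl]methyl}-2-(3,4-dimethoxyphenyl)-4-ethenyloxolan-3-yl]methanol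
Product: 17 (2S,3R,4S)-4-{[4-(benzyloxy)-3-methoxyphenyl]methyl}-3-[(benzyloxy)methyl]-2-(3,4-dimethoxyphenyl)-4-ethenyloxolane
Conditions: NaH, BnBr, Bu4NI (cat.), THF, 0 → 25 °C
Reagents that add atoms: benzyl bromide, BrCc1ccccc1
Why: Williamson etherification of the primary alkoxide; the ether keeps the hydroxyl out of the palladium oxidation and the peracid step and falls together with the phenol benzyl ether at the end.

Step 13
Reactants: 17 (2S,3R,4S)-4-{[4-(benzyloxy)-3-methoxyphenyl]methyl}-3-[(benzyloxy)methyl]-2-(3,4-dimethoxyphenyl)-4-ethenyloxolane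
Product: 18 1-[(2S,3R,4S)-4-{[4-(benzyloxy)-3-methoxyphenyl]methyl}-3-[(benzyloxy)methyl]-2-(3,4-dimethoxyphenyl)oxolan-4-yl]ethan-1-one
Conditions: PdCl2 (10 mol %), CuCl (30 mol %), O2 (1 atm), DMF/H2O 7:1, 25 °C
Reagents that add atoms: water, O
Why: Tsuji–Wacker oxidation: Markovnikov hydroxypalladation of the monosubstituted alkene by divalent palladium and β-hydride elimination give the methyl ketone, and since C4 is quaternary no alkene migration can compete.

Step 14
Reactants: 18 1-[(2S,3R,4S)-4-{[4-(benzyloxy)-3-methoxyphenyl]methyl}-3-[(benzyloxy)methyl]-2-(3,4-dimethoxyphenyl)oxolan-4-yl]ethan-1-one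
Product: 19 (2S,3R,4S)-4-{[4-(benzyloxy)-3-methoxyphenyl]methyl}-3-[(benzyloxy)methyl]-2-(3,4-dimethoxyphenyl)oxolan-4-yl acetate
Conditions: mCPBA, CH2Cl2, 0 → 25 °C
Reagents that add atoms: 3-chloroperoxybenzoic acid, OOC(=O)c1cccc(Cl)c1
Why: Baeyer–Villiger oxidation; in the peroxyhemiketal adduct the tertiary C4 migrates in preference to methyl and with retention, so the C–C configuration set in step 9 becomes the C–O configuration of the tertiary acetate.

Step 15
Reactants: 19 (2S,3R,4S)-4-{[4-(benzyloxy)-3-methoxyphenyl]methyl}-3-[(benzyloxy)methyl]-2-(3,4-dimethoxyphenyl)oxolan-4-yl acetate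
Product: 20 (2S,3R,4S)-2-(3,4-dimethoxyphenyl)-4-[(4-hydroxy-3-methoxyphenyl)methyl]-3-(hydroxymethyl)oxolan-4-yl acetate (target)
Conditions: H2 (1 atm), Pd/C (10 wt % Pd), EtOAc, 25 °C
Reagents that add atoms: none
Why: hydrogenolysis of the aryl and the primary alkyl benzyl ether under neutral conditions, which avoids acetyl migration from the tertiary to the primary oxygen; the hindered, electron-rich cyclic benzylic C2–O1 bond should cleave more slowly, and the reaction is stopped once both benzyl groups are gone.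

**Compound list**
1 | eugenol (4-allyl-2-methoxyphenol) | COc1cc(CC=C)ccc1O | starting material
2 | 4-allyl-1-(benzyloxy)-2-methoxybenzene | COc1cc(CC=C)ccc1OCc1ccccc1 | intermediate
3 | (±)-3-[4-(benzyloxy)-3-methoxyphenyl]propane-1,2-diol | COc1cc(CC(O)CO)ccc1OCc1ccccc1 | intermediate
4 | (±)-1-[4-(benzyloxy)-3-methoxyphenyl]-3-[(tert-butyldimethylsilyl)oxy]propan-2-ol | COc1cc(CC(O)CO[Si](C)(C)C(C)(C)C)ccc1OCc1ccccc1 | intermediate
5 | 1-[4-(benzyloxy)-3-methoxyphenyl]-3-[(tert-butyldimethylsilyl)oxy]propan-2-one | COc1cc(CC(=O)CO[Si](C)(C)C(C)(C)C)ccc1OCc1ccccc1 | intermediate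
6 | vinylmagnesium bromide | C=C[Mg]Br | starting material
7 | (±)-1-[4-(benzyloxy)-3-methoxyphenyl]-2-{[(tert-butyldimethylsilyl)oxy]methyl}but-3-en-2-ol | COc1cc(CC(O)(C=C)CO[Si](C)(C)C(C)(C)C)ccc1OCc1ccccc1 | intermediate
8 | (±)-2-{[4-(benzyloxy)-3-methoxyphenyl]methyl}but-3-ene-1,2-diol | COc1cc(CC(O)(C=C)CO)ccc1OCc1ccccc1 | intermediate
9 | (±)-4-{[4-(benzyloxy)-3-methoxyphenyl]methyl}-4-ethenyl-1,3-dioxolan-2-one | C=CC1(Cc2ccc(OCc3ccccc3)c(OC)c2)COC(=O)O1 | intermediate
10 | 3,4-dimethoxybenzaldehyde | COc1ccc(C=O)cc1OC | starting material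
11 | dimethyl malonate | COC(=O)CC(=O)OC | starting material
12 | dimethyl 2-[(3,4-dimethoxyphenyl)methylidene]propanedioate | COC(=O)C(=Cc1ccc(OC)c(OC)c1)C(=O)OC | intermediate
13 | dimethyl (2R,4S)-4-{[4-(benzyloxy)-3-methoxyphenyl]methyl}-2-(3,4-dimethoxyphenyl)-4-ethenyloxolane-3,3-dicarboxylate | COc1cc(C[C@@]2(C=C)CO[C@H](c3ccc(OC)c(OC)c3)C2(C(=O)OC)C(=O)OC)ccc1OCc1ccccc1 | intermediate
14 | methyl (2S,3R,4S)-4-{[4-(benzyloxy)-3-methoxyphenyl]methyl}-2-(3,4-dimethoxyphenyl)-4-ethenyloxolane-3-carboxylate (2,3-cis ester) | COc1cc(C[C@@]2(C=C)CO[C@H](c3ccc(OC)c(OC)c3)[C@@H]2C(=O)OC)ccc1OCc1ccccc1 | intermediate (not isolated)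
15 | methyl (2S,3S,4S)-4-{[4-(benzyloxy)-3-methoxyphenyl]methyl}-2-(3,4-dimethoxyphenyl)-4-ethenyloxolane-3-carboxylate (2,3-trans ester) | COc1cc(C[C@@]2(C=C)CO[C@H](c3ccc(OC)c(OC)c3)[C@H]2C(=O)OC)ccc1OCc1ccccc1 | intermediate
16 | [(2S,3R,4S)-4-{[4-(benzyloxy)-3-methoxyphenyl]methyl}-2-(3,4-dimethoxyphenyl)-4-ethenyloxolan-3-yl]methanol | COc1cc(C[C@@]2(C=C)CO[C@H](c3ccc(OC)c(OC)c3)[C@H]2CO)ccc1OCc1ccccc1 | intermediate
17 | (2S,3R,4S)-4-{[4-(benzyloxy)-3-methoxyphenyl]methyl}-3-[(benzyloxy)methyl]-2-(3,4-dimethoxyphenyl)-4-ethenyloxolane | COc1cc(C[C@@]2(C=C)CO[C@H](c3ccc(OC)c(OC)c3)[C@H]2COCc2ccccc2)ccc1OCc1ccccc1 | intermediate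
18 | 1-[(2S,3R,4S)-4-{[4-(benzyloxy)-3-methoxyphenyl]methyl}-3-[(benzyloxy)methyl]-2-(3,4-dimethoxyphenyl)oxolan-4-yl]ethan-1-one | COc1cc(C[C@@]2(C(C)=O)CO[C@H](c3ccc(OC)c(OC)c3)[C@H]2COCc2ccccc2)ccc1OCc1ccccc1 | intermediate
19 | (2S,3R,4S)-4-{[4-(benzyloxy)-3-methoxyphenyl]methyl}-3-[(benzyloxy)methyl]-2-(3,4-dimethoxyphenyl)oxolan-4-yl acetate | COc1cc(C[C@@]2(OC(C)=O)CO[C@H](c3ccc(OC)c(OC)c3)[C@H]2COCc2ccccc2)ccc1OCc1ccccc1 | intermediate
20 | (2S,3R,4S)-2-(3,4-dimethoxyphenyl)-4-[(4-hydroxy-3-methoxyphenyl)methyl]-3-(hydroxymethyl)oxolan-4-yl acetate | COc1cc(C[C@@]2(OC(C)=O)CO[C@H](c3ccc(OC)c(OC)c3)[C@H]2CO)ccc1O | target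

**Step count and risks**
Total: 15 steps. Longest linear sequence: 14 steps (steps 1–7 and 9–15, from eugenol).

Steps most likely to fail:

1. Step 9. The oxa-Michael addition of the tethered alkoxide to the electron-rich diester 12 may be too slow, so that the π-allylpalladium intermediate is lost by β-hydride elimination at the benzylic CH2 to a 1,3-diene; ring closure at the doubly quaternary C3–C4 bond may also be sluggish.
   - The fallback sets out from 9 and 10 and changes the acceptor to a far more electrophilic cyclic malonate.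
   - Aldehyde 10 is condensed with Meldrum's acid (water, 75 °C) to 5-[(3,4-dimethoxyphenyl)methylidene]-2,2-dimethyl-1,3-dioxane-4,6-dione F1.
   - The same Pd2(dba)3·CHCl3/phosphoramidite catalyst should join 9 and F1 to the spirocyclic Meldrum's acid cycloadduct F2.
   - NaOMe in MeOH opens the dioxanedione to the malonic half ester F3, which after acidification is decarboxylated by heating in toluene.
   - The NaOMe equilibration of step 10 then gives 15, where the route is rejoined.

2. Step 14. Peracid addition to the neopentyl-type ketone carbonyl may be slow enough for oxidation of the two electron-rich arenes to compete.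
   - The fallback sets out from 17, bypasses 18 and changes the oxidation level of the migrating-group partner.
   - OsO4 (cat.)/NaIO4/2,6-lutidine in dioxane/H2O cleaves the vinyl group to the aldehyde F4.
   - The much less hindered α-quaternary aldehyde is oxidised by mCPBA, with tertiary-alkyl migration and retention, to the formate F5.
   - KHCO3 in MeOH releases the tertiary alcohol F6.
   - Ac2O/DMAP/Et3N acetylates it to 19, where the route is rejoined.

3. Step 13. Coordination of palladium by the homoallylic ring oxygen or the benzyl ether oxygen may steer hydroxypalladation to the terminal carbon (aldehyde), or the hindered alkene may react sluggishly.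
   - The fallback sets out from 17 and replaces oxypalladation by hydrogen-atom-transfer hydration, whose regiochemistry follows radical stability and not coordination.
   - Mukaiyama hydration (Co(acac)2 cat., PhSiH3, O2, THF, 25 °C) should give the secondary alcohol F7 as a mixture of carbinol epimers.
   - Dess–Martin oxidation converts F7 into 18, where the route is rejoined.

**Further compounds**
F1 | step 9 | 5-[(3,4-dimethoxyphenyl)methylidene]-2,2-dimethyl-1,3-dioxane-4,6-dione | COc1ccc(C=C2C(=O)OC(C)(C)OC2=O)cc1OC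
F2 | step 9 | spirocyclic Meldrum's acid cycloadduct: (2R,4S)-configured ring A of 13 with C3 spiro-fused to C5 of 2,2-dimethyl-1,3-dioxane-4,6-dione | COc1cc(C[C@@]2(C=C)CO[C@H](c3ccc(OC)c(OC)c3)C24C(=O)OC(C)(C)OC4=O)ccc1OCc1ccccc1
F3 | step 9 | (2R,4S)-4-{[4-(benzyloxy)-3-methoxyphenyl]methyl}-2-(3,4-dimethoxyphenyl)-4-ethenyl-3-(methoxycarbonyl)oxolane-3-carboxylic acid (malonic half ester, C3 epimers) | COc1cc(C[C@@]2(C=C)CO[C@H](c3ccc(OC)c(OC)c3)C2(C(=O)OC)C(O)=O)ccc1OCc1ccccc1
F4 | step 14 | (2S,3R,4S)-4-{[4-(benzyloxy)-3-methoxyphenyl]methyl}-3-[(benzyloxy)methyl]-2-(3,4-dimethoxyphenyl)oxolane-4-carbaldehyde | COc1cc(C[C@@]2(C=O)CO[C@H](c3ccc(OC)c(OC)c3)[C@H]2COCc2ccccc2)ccc1OCc1ccccc1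
F5 | step 14 | (2S,3R,4S)-4-{[4-(benzyloxy)-3-methoxyphenyl]methyl}-3-[(benzyloxy)methyl]-2-(3,4-dimethoxyphenyl)oxolan-4-yl formate | COc1cc(C[C@@]2(OC=O)CO[C@H](c3ccc(OC)c(OC)c3)[C@H]2COCc2ccccc2)ccc1OCc1ccccc1
F6 | step 14 | (2S,3R,4S)-4-{[4-(benzyloxy)-3-methoxyphenyl]methyl}-3-[(benzyloxy)methyl]-2-(3,4-dimethoxyphenyl)oxolan-4-ol | COc1cc(C[C@@]2(O)CO[C@H](c3ccc(OC)c(OC)c3)[C@H]2COCc2ccccc2)ccc1OCc1ccccc1
F7 | step 13 | 1-[(2S,3R,4S)-4-{[4-(benzyloxy)-3-methoxyphenyl]methyl}-3-[(benzyloxy)methyl]-2-(3,4-dimethoxyphenyl)oxolan-4-yl]ethan-1-ol (carbinol epimers) | COc1cc(C[C@@]2(C(C)O)CO[C@H](c3ccc(OC)c(OC)c3)[C@H]2COCc2ccccc2)ccc1OCc1ccccc1
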